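The earlier runs and the new flask are simulated for an exercise, and the scatter is random.

The vessel is closed, stirred and isothermal; solid X enters solution while D becomes J.

- autumn: D 1 M; X 0.80 equiv; run made earlier
- flask: D 2.0 M; X 0.800 equiv; time 80 min

autumn run (percent of the D charged)

| time / min | J / % | D / % |
|---|---|---|
| 2.50 | 31.9 | 66.7 |
| 8.00 | 57.5 | 38.2 |
| 30.0 | 52.3 | 22.4 |
| 90.0 | 36.9 | 20.9 |

(scatter of a reading: 0.5 percentage points)

- when, up to 80 min, the flask holds most J
- the amount of J, in percent of the D charged, at that time

- given per volume of solution although it is solid: X
- at the start none of X is in solution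

Down the D column, the autumn run levels off at 20.9%, near the excess f = 20.0% left by the equivalents of X, the limiting reagent. A second-order law integrates so that ln(D/(D−f)) is straight in time, and the first 2 rows give slope s = 0.0700 min⁻¹ after a delay of 0.595 min.

Across the rows, the missing share M = 100 − D − J grows from 4.30% at 8.00 min to 25.3% at 30.0 min. Dividing that gain by the mean J and the time gives the loss constant λ = 0.0174 min⁻¹, the fraction of J lost per minute over that stretch of the autumn run. The last rows give less, 0.00632 min⁻¹, so λ is no constant of the whole autumn run.

My own reckoning keeps λ and the delay unchanged in the flask while formation speeds up to g·D(D−f), with g = 0.700 min⁻¹. Setting this equal to λJ, with J near the autumn reading 57.5%, puts the top at D = 25.6%, at 9.88 min.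

The forecast gives 6.5 min and 61%, reasoning that “Doubling the concentrations halves the time scale of both second-order steps”. The two part on the time, the reckoning standing later.

The flask tops at 10.4 min with 64.7% of J.

    X ⇌ L, rate k1*(cs1 - [L]) while solid is left; crystals form when [L] > cs1 (solubility = 0.940 M, k = 0.0140 s⁻¹)
    D + L → J + Z (k = 0.00620 M⁻¹ s⁻¹)
    J ⇌ E (K = 1.30, k = 3.40 × 10⁻⁴ s⁻¹)

Here L is dissolved X, Z a by-product and E the other product, which is the missing share M. In the flask, the step from D + L to J + Z has half of its turnover up to 80 min behind it by 3.21 min, sooner than the 22.1 min of the step from J to E. Carried to the neighbour flask left until 20 min, λ with the mean J adds 10 percentage points to the 9.21% of E at the top, giving 19.6%, and that neighbour holds 19.3%.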